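**Retrosynthetic overview**

1. The target is cut in its pyran ring at the aryl C–CH= bond and the O–CMe2 bond, giving triphenol 15 and 3-methylbut-2-enal 16 (domino Knoevenagel/oxa-6π annulation, last step).
2. Enabling feature: ring A of 15 has exactly one C–H, between two phenolic C–OH carbons, and the O–H next to the ketone is locked in a six-membered O–H···O=C hydrogen-bond ring, so that carbon attacks the aldehyde and the free para oxygen closes the pyran.
3. The C-prenyl group of 15 comes from the chelated oxygen by a para-Claisen–Cope shift of prenyl ether 11, made from phenol 9 and prenol; 9 comes from the symmetric 2,6-dimethoxy ketone 8 by mono-demethylation.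
4. The 1,2-diketone of 8 is assembled in one flask from two aryllithiums and 1,4-dimethylpiperazine-2,3-dione; the ring A nucleophile comes from lithiation of silyl ether 2 between its two methoxy groups.
5. Ring order: rings A and B are bought as benzene rings; the pyran ring is the only ring made and is closed last.

Key step: step 7

Remark on the chemistry: the target has no stereocentre and no E/Z-isomeric double bond outside the pyran ring, so no stereocontrol is needed.

**Step 1**
Reactants: 1 3,5-dimethoxyphenol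
Product: 2 (3,5-dimethoxyphenoxy)tri(propan-2-yl)silane
Conditions: TIPSCl, imidazole, DMF, 0 °C to rt
Reagents that add atoms: chlorotri(propan-2-yl)silane (TIPSCl), CC(C)[Si](Cl)(C(C)C)C(C)C
Why: Imidazole-promoted O-silylation of the phenol (silyl ether formation), which installs a bulky, non-coordinating group that neither directs lithiation nor is attacked by n-BuLi in step 2.

**Step 2**
Reactants: 2 (3,5-dimethoxyphenoxy)tri(propan-2-yl)silane; 3 1,4-dimethylpiperazine-2,3-dione; 4 (4-bromophenoxy)tri(propan-2-yl)silane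
Product: 8 1-[2,6-dimethoxy-4-(triisopropylsilyloxy)phenyl]-2-[4-(triisopropylsilyloxy)phenyl]ethane-1,2-dione, via dimethoxyaryllithium 5 (not isolated), via silyloxyphenyllithium 6 (not isolated), via lithium hemiaminal alkoxide 7 (not isolated)
Conditions: 2, n-BuLi, THF, 0 °C to rt; add to 3, THF, −78 to 0 °C; then 6 (from 4, n-BuLi, THF, −78 °C), −78 °C to rt; aq. HCl (1 M)
Reagents that add atoms: none
Why: Directed ortho-metalation of 2 occurs at the carbon flanked by both methoxy groups (the silyloxy group is a poor director), and the sequential addition of two different aryllithiums to the cyclic oxamide 3 is a known route to unsymmetrical 1,2-diketones, each amide carbonyl being held as a lithium hemiaminal until the acidic work-up releases both ketones.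

**Step 3**
Reactants: 8 1-[2,6-dimethoxy-4-(triisopropylsilyloxy)phenyl]-2-[4-(triisopropylsilyloxy)phenyl]ethane-1,2-dione
Product: 9 1-[2-hydroxy-6-methoxy-4-(triisopropylsilyloxy)phenyl]-2-[4-(triisopropylsilyloxy)phenyl]ethane-1,2-dione
Conditions: BCl3 (1.2 equiv), CH2Cl2, −78 to 0 °C; then H2O
Reagents that add atoms: none
Why: Chelation-controlled Lewis acid ether cleavage: BCl3 bridges the ring A ketone oxygen and one ortho methoxy oxygen and removes that methyl group only, the boron chelate so formed shielding the second, symmetry-equivalent methoxy group, while the silyl ethers lack such activation.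

**Step 4**
Reactants: 9 1-[2-hydroxy-6-methoxy-4-(triisopropylsilyloxy)phenyl]-2-[4-(triisopropylsilyloxy)phenyl]ethane-1,2-dione; 10 3-methylbut-2-en-1-ol
Product: 11 1-[2-methoxy-6-(3-methylbut-2-enyloxy)-4-(triisopropylsilyloxy)phenyl]-2-[4-(triisopropylsilyloxy)phenyl]ethane-1,2-dione
Conditions: PPh3, DIAD, THF, 0 °C to rt
Reagents that add atoms: none
Why: Mitsunobu etherification of the hydrogen-bonded phenol (acidic enough for the betaine) by SN2 attack at the primary carbon of 10, under neutral conditions that leave both silyl ethers in place.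

**Step 5**
Reactants: 11 1-[2-methoxy-6-(3-methylbut-2-enyloxy)-4-(triisopropylsilyloxy)phenyl]-2-[4-(triisopropylsilyloxy)phenyl]ethane-1,2-dione
Product: 14 1-[6-hydroxy-2-methoxy-3-(3-methylbut-2-enyl)-4-(triisopropylsilyloxy)phenyl]-2-[4-(triisopropylsilyloxy)phenyl]ethane-1,2-dione, via ortho-dienone 12 (not isolated), via para-dienone 13 (not isolated)
Conditions: Eu(fod)3 (10 mol%; fod = 6,6,7,7,8,8,8-heptafluoro-2,2-dimethyloctane-3,5-dionate), NaHCO3, PhCl, 85 °C
Reagents that add atoms: none
Why: Aromatic Claisen rearrangement followed by Cope rearrangement (para-Claisen–Cope), promoted by europium chelation of the ether oxygen and the neighbouring ketone: the first [3,3] shift reaches the only free ortho carbon (dienone 12, reverse prenyl group), the second [3,3] shift carries the group on to the para carbon in its normal prenyl form (dienone 13), and tautomerisation gives the chelated phenol.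

**Step 6**
Reactants: 14 1-[6-hydroxy-2-methoxy-3-(3-methylbut-2-enyl)-4-(triisopropylsilyloxy)phenyl]-2-[4-(triisopropylsilyloxy)phenyl]ethane-1,2-dione
Product: 15 1-[4,6-dihydroxy-2-methoxy-3-(3-methylbut-2-enyl)phenyl]-2-(4-hydroxyphenyl)ethane-1,2-dione
Conditions: TBAF (2.5 equiv), AcOH (2.5 equiv), THF, 0 °C
Reagents that add atoms: none
Why: Fluoride-induced desilylation of the two aryl silyl ethers, buffered with AcOH so that the phenoxides of the 1,2-diketone are not exposed to strongly basic conditions.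

**Step 7**
Reactants: 15 1-[4,6-dihydroxy-2-methoxy-3-(3-methylbut-2-enyl)phenyl]-2-(4-hydroxyphenyl)ethane-1,2-dione; 16 3-methylbut-2-enal
Product: 18 1-[5-hydroxy-7-methoxy-2,2-dimethyl-8-(3-methylbut-2-enyl)-2H-chromen-6-yl]-2-(4-hydroxyphenyl)ethane-1,2-dione, via ortho-quinone methide 17 (not isolated)
Conditions: 16 (3 equiv), pyridine, 120 °C, sealed tube, argon
Reagents that add atoms: none
Why: Pyridine mediates an aldol-type (Knoevenagel) addition of the single ring A C–H carbon of 15, which lies between two phenolic C–OH carbons, to the aldehyde carbon of 16 (aryl C–CH bond), loss of water then gives the vinylogous ortho-quinone methide 17, and its 1-oxatriene closes by a thermal disrotatory oxa-6π electrocyclisation (O–CMe2 bond), the whole being a formal (3+3) annulation. The closest known reaction type is the chromene synthesis from resorcinol-type 2,4-dihydroxyaryl ketones and 3-methylbut-2-enal in hot pyridine. The pyran ring is thus closed by an electrocyclic ring closure of a (Z)-dienone and no stereocentre is formed, because the new sp3 carbon carries two methyl groups. The step needs site selectivity at carbon and at oxygen: the carbon site is fixed because ring A has no other C–H and ring B, a monohydric para-acylphenol, is too weak a nucleophile under these conditions. The oxygen site is fixed by the six-membered O–H···O=C hydrogen-bond ring between the ortho hydroxy group and the neighbouring ketone, since only the quinone methide tautomer whose carbonyl sits on the para oxygen keeps this chelate, so that oxygen, next to the prenyl-bearing carbon, ends up in the pyran. A tertiary amine is chosen because primary amine catalysts would condense with the 1,2-diketone.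

**Compound list**

1 | 3,5-dimethoxyphenol | COc1cc(O)cc(OC)c1 | starting material
2 | (3,5-dimethoxyphenoxy)tri(propan-2-yl)silane | COc1cc(O[Si](C(C)C)(C(C)C)C(C)C)cc(OC)c1 | intermediate
3 | 1,4-dimethylpiperazine-2,3-dione | CN1CCN(C)C(=O)C1=O | starting material
4 | (4-bromophenoxy)tri(propan-2-yl)silane | Brc1ccc(O[Si](C(C)C)(C(C)C)C(C)C)cc1 | starting material
5 | [2,6-dimethoxy-4-(triisopropylsilyloxy)phenyl]lithium | COc1cc(O[Si](C(C)C)(C(C)C)C(C)C)cc(OC)c1[Li] | intermediate
6 | [4-(triisopropylsilyloxy)phenyl]lithium | [Li]c1ccc(O[Si](C(C)C)(C(C)C)C(C)C)cc1 | intermediate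
7 | lithium 2-[2,6-dimethoxy-4-(triisopropylsilyloxy)phenyl]-1,4-dimethyl-3-oxopiperazin-2-olate (racemic) | CN1CCN(C)C(O[Li])(c2c(OC)cc(O[Si](C(C)C)(C(C)C)C(C)C)cc2OC)C1=O | intermediate
8 | 1-[2,6-dimethoxy-4-(triisopropylsilyloxy)phenyl]-2-[4-(triisopropylsilyloxy)phenyl]ethane-1,2-dione | COc1cc(O[Si](C(C)C)(C(C)C)C(C)C)cc(OC)c1C(=O)C(=O)c1ccc(O[Si](C(C)C)(C(C)C)C(C)C)cc1 | intermediate
9 | 1-[2-hydroxy-6-methoxy-4-(triisopropylsilyloxy)phenyl]-2-[4-(triisopropylsilyloxy)phenyl]ethane-1,2-dione | COc1cc(O[Si](C(C)C)(C(C)C)C(C)C)cc(O)c1C(=O)C(=O)c1ccc(O[Si](C(C)C)(C(C)C)C(C)C)cc1 | intermediate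
10 | 3-methylbut-2-en-1-ol | CC(C)=CCO | starting material
11 | 1-[2-methoxy-6-(3-methylbut-2-enyloxy)-4-(triisopropylsilyloxy)phenyl]-2-[4-(triisopropylsilyloxy)phenyl]ethane-1,2-dione | COc1cc(O[Si](C(C)C)(C(C)C)C(C)C)cc(OCC=C(C)C)c1C(=O)C(=O)c1ccc(O[Si](C(C)C)(C(C)C)C(C)C)cc1 | intermediate
12 | 1-[2-methoxy-5-(2-methylbut-3-en-2-yl)-6-oxo-4-(triisopropylsilyloxy)cyclohexa-1,3-dien-1-yl]-2-[4-(triisopropylsilyloxy)phenyl]ethane-1,2-dione (racemic) | COC1=C(C(=O)C(=O)c2ccc(O[Si](C(C)C)(C(C)C)C(C)C)cc2)C(=O)C(C(C)(C)C=C)C(O[Si](C(C)C)(C(C)C)C(C)C)=C1 | intermediate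
13 | 1-[2-methoxy-3-(3-methylbut-2-enyl)-6-oxo-4-(triisopropylsilyloxy)cyclohexa-1,4-dien-1-yl]-2-[4-(triisopropylsilyloxy)phenyl]ethane-1,2-dione (racemic) | COC1=C(C(=O)C(=O)c2ccc(O[Si](C(C)C)(C(C)C)C(C)C)cc2)C(=O)C=C(O[Si](C(C)C)(C(C)C)C(C)C)C1CC=C(C)C | intermediate
14 | 1-[6-hydroxy-2-methoxy-3-(3-methylbut-2-enyl)-4-(triisopropylsilyloxy)phenyl]-2-[4-(triisopropylsilyloxy)phenyl]ethane-1,2-dione | COc1c(CC=C(C)C)c(O[Si](C(C)C)(C(C)C)C(C)C)cc(O)c1C(=O)C(=O)c1ccc(O[Si](C(C)C)(C(C)C)C(C)C)cc1 | intermediate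
15 | 1-[4,6-dihydroxy-2-methoxy-3-(3-methylbut-2-enyl)phenyl]-2-(4-hydroxyphenyl)ethane-1,2-dione | COc1c(CC=C(C)C)c(O)cc(O)c1C(=O)C(=O)c1ccc(O)cc1 | intermediate
16 | 3-methylbut-2-enal | CC(C)=CC=O | starting material
17 | 1-[2-hydroxy-6-methoxy-5-(3-methylbut-2-enyl)-3-(3-methylbut-2-enylidene)-4-oxocyclohexa-1,5-dien-1-yl]-2-(4-hydroxyphenyl)ethane-1,2-dione | COC1=C(CC=C(C)C)C(=O)C(=CC=C(C)C)C(O)=C1C(=O)C(=O)c1ccc(O)cc1 | intermediate
18 | 1-[5-hydroxy-7-methoxy-2,2-dimethyl-8-(3-methylbut-2-enyl)-2H-chromen-6-yl]-2-(4-hydroxyphenyl)ethane-1,2-dione | COc1c(CC=C(C)C)c2c(c(O)c1C(=O)C(=O)c1ccc(O)cc1)C=CC(C)(C)O2 | target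

**Totals**

Total step count: 7. Longest linear sequence: 7 steps (1 to 18).

**Steps most likely to fail**

Step 2. The first hemiaminal alkoxide 7 may collapse before the second aryllithium arrives, so that one aryllithium adds twice or the freed ketone is attacked. The fallback builds the diketone by alkyne oxidation and sets out from 2 and 4. Compound 2 is lithiated as before and quenched with iodine to give (4-iodo-3,5-dimethoxyphenoxy)tri(propan-2-yl)silane F1. Compound 4 is coupled with ethynyltrimethylsilane (Sonogashira coupling, PdCl2(PPh3)2, CuI, Et3N) to give trimethyl{[4-(triisopropylsilyloxy)phenyl]ethynyl}silane F2, which is C-desilylated (K2CO3, MeOH, 0 °C) to (4-ethynylphenoxy)tri(propan-2-yl)silane F3. Sonogashira coupling of F1 with F3 should give {4-[(2,6-dimethoxy-4-(triisopropylsilyloxy)phenyl)ethynyl]phenoxy}tri(propan-2-yl)silane F4. Oxidation of the alkyne (PdCl2 cat., DMSO, 140 °C) brings the route back at 8.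

Step 5. The ortho-dienone 12 may tautomerise to the phenol before the Cope shift, which would fix a 2-methylbut-3-en-2-yl group at the ortho carbon. The fallback blocks that carbon first by reversing the order of annulation and prenyl transfer, and sets out from 9. Desilylation (TBAF, AcOH) gives 1-(2,4-dihydroxy-6-methoxyphenyl)-2-(4-hydroxyphenyl)ethane-1,2-dione F5. Annulation with 16 in hot pyridine, directed by the same hydrogen-bond chelate to the carbon between the two hydroxy groups, should give 1-(5-hydroxy-7-methoxy-2,2-dimethyl-2H-chromen-6-yl)-2-(4-hydroxyphenyl)ethane-1,2-dione F6. Selective silylation of the unchelated phenol (TIPSCl, imidazole) gives 1-(5-hydroxy-7-methoxy-2,2-dimethyl-2H-chromen-6-yl)-2-[4-(triisopropylsilyloxy)phenyl]ethane-1,2-dione F7. Mitsunobu reaction with 10 gives 1-[7-methoxy-2,2-dimethyl-5-(3-methylbut-2-enyloxy)-2H-chromen-6-yl]-2-[4-(triisopropylsilyloxy)phenyl]ethane-1,2-dione F8. Its para-Claisen–Cope rearrangement now starts from a fully substituted ortho carbon, so that only the para product can rearomatise, giving 1-[5-hydroxy-7-methoxy-2,2-dimethyl-8-(3-methylbut-2-enyl)-2H-chromen-6-yl]-2-[4-(triisopropylsilyloxy)phenyl]ethane-1,2-dione F9. Desilylation (TBAF, AcOH) brings the route back at 18.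

Step 7. Carbon–carbon bond formation at the acyl-deactivated ring may be slow, with self-condensation of the enal taking over. The fallback delivers the aldehyde inside a boron template and sets out from 15. Condensation of 15 with 16 and phenylboronic acid (propionic acid cat., toluene, water separator) should give racemic 1-[5-hydroxy-7-methoxy-8-(3-methylbut-2-enyl)-4-(2-methylprop-1-enyl)-2-phenyl-4H-1,3,2-benzodioxaborinin-6-yl]-2-(4-hydroxyphenyl)ethane-1,2-dione F10, in which the aryl C–C bond is already in place. Heating F10 expels the boron unit, regenerates the quinone methide 17 and, after electrocyclisation, brings the route back at 18.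

**Further compounds**

F1 | step 2 | (4-iodo-3,5-dimethoxyphenoxy)tri(propan-2-yl)silane | COc1cc(O[Si](C(C)C)(C(C)C)C(C)C)cc(OC)c1I
F2 | step 2 | trimethyl{[4-(triisopropylsilyloxy)phenyl]ethynyl}silane | C[Si](C)(C)C#Cc1ccc(O[Si](C(C)C)(C(C)C)C(C)C)cc1
F3 | step 2 | (4-ethynylphenoxy)tri(propan-2-yl)silane | C#Cc1ccc(O[Si](C(C)C)(C(C)C)C(C)C)cc1
F4 | step 2 | {4-[(2,6-dimethoxy-4-(triisopropylsilyloxy)phenyl)ethynyl]phenoxy}tri(propan-2-yl)silane | COc1cc(O[Si](C(C)C)(C(C)C)C(C)C)cc(OC)c1C#Cc1ccc(O[Si](C(C)C)(C(C)C)C(C)C)cc1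
F5 | step 5 | 1-(2,4-dihydroxy-6-methoxyphenyl)-2-(4-hydroxyphenyl)ethane-1,2-dione | COc1cc(O)cc(O)c1C(=O)C(=O)c1ccc(O)cc1
F6 | step 5 | 1-(5-hydroxy-7-methoxy-2,2-dimethyl-2H-chromen-6-yl)-2-(4-hydroxyphenyl)ethane-1,2-dione | COc1cc2c(c(O)c1C(=O)C(=O)c1ccc(O)cc1)C=CC(C)(C)O2
F7 | step 5 | 1-(5-hydroxy-7-methoxy-2,2-dimethyl-2H-chromen-6-yl)-2-[4-(triisopropylsilyloxy)phenyl]ethane-1,2-dione | COc1cc2c(c(O)c1C(=O)C(=O)c1ccc(O[Si](C(C)C)(C(C)C)C(C)C)cc1)C=CC(C)(C)O2
F8 | step 5 | 1-[7-methoxy-2,2-dimethyl-5-(3-methylbut-2-enyloxy)-2H-chromen-6-yl]-2-[4-(triisopropylsilyloxy)phenyl]ethane-1,2-dione | COc1cc2c(c(OCC=C(C)C)c1C(=O)C(=O)c1ccc(O[Si](C(C)C)(C(C)C)C(C)C)cc1)C=CC(C)(C)O2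
F9 | step 5 | 1-[5-hydroxy-7-methoxy-2,2-dimethyl-8-(3-methylbut-2-enyl)-2H-chromen-6-yl]-2-[4-(triisopropylsilyloxy)phenyl]ethane-1,2-dione | COc1c(CC=C(C)C)c2c(c(O)c1C(=O)C(=O)c1ccc(O[Si](C(C)C)(C(C)C)C(C)C)cc1)C=CC(C)(C)O2
F10 | step 7 | 1-[5-hydroxy-7-methoxy-8-(3-methylbut-2-enyl)-4-(2-methylprop-1-enyl)-2-phenyl-4H-1,3,2-benzodioxaborinin-6-yl]-2-(4-hydroxyphenyl)ethane-1,2-dione (racemic) | COc1c(CC=C(C)C)c2OB(c3ccccc3)OC(C=C(C)C)c2c(O)c1C(=O)C(=O)c1ccc(O)cc1
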